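## Retrosynthetic overview
1. 17 ⇒ 16 ⇒ 15 ⇒ 14: orthogonal ethers fix the acyl pattern. Bn sits on O4/O5 (removed last with H2), PMB on O3 (DDQ), and 2-OH is free. O2 and O3 are acetylated together.
2. 14 ⇒ 13 ⇒ 12: the oxirane (last ring) comes from 2-OH-directed epoxidation. C2 comes from Luche reduction of an enone.
3. 12 ⇒ 9 + 10: the C1–C7 bond and the benzoate are installed in one operation by the proposed DMAP-relay Morita–Baylis–Hillman benzoyloxymethylation with an acylal.
4. 9 ⇒ 6: the carbocycle (first ring of the target, C1–C6 bond) comes from Ferrier II carbocyclisation followed by dehydration.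
5. 6 ⇒ 1: methyl α-D-glucopyranoside. Glucose C2/C3/C4 become C5/C4/C3, and glucose C5/C6/C1 become C2/C1/C6.

Convention: the target is read as [(1S,2R,3S,4R,5R,6S)-2,3-diacetoxy-4,5-dihydroxy-7-oxabicyclo[4.1.0]heptan-1-yl]methyl benzoate. Drawn with C1→C6 clockwise, the oxirane O is down, 2-OAc down, 3-OAc up, 4-OH down, 5-OH up and CH2OBz (C7) up. This numbering is used for all carbocycles in the "Why" lines.

Assumption: methylene dibenzoate 10 is taken as a catalogue chemical; if out of stock it is made in one operation from CH2Br2 and sodium benzoate.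

## Route

Step 1
Reactants: 1 methyl α-D-glucopyranoside
Product: 2 methyl 4,6-O-[(R)-4-methoxybenzylidene]-α-D-glucopyranoside
Conditions: 4-MeOC6H4CH(OMe)2, CSA (5 mol %), DMF, 55 °C, 200 mbar
Reagents that add atoms: 4-methoxybenzaldehyde dimethyl acetal, COC(OC)c1ccc(OC)cc1
Why: Acid-catalysed transacetalisation under thermodynamic control; only the 4,6-diol gives the trans-decalin-type 1,3-dioxane, whose new acetal centre is (R) with the aryl group equatorial.

Step 2
Reactants: 2 methyl 4,6-O-[(R)-4-methoxybenzylidene]-α-D-glucopyranoside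
Product: 3 methyl 2,3-di-O-benzyl-4,6-O-[(R)-4-methoxybenzylidene]-α-D-glucopyranoside
Conditions: NaH, BnBr, DMF, 0 °C → rt
Reagents that add atoms: benzyl bromide, BrCc1ccccc1
Why: Williamson etherification of the two remaining hydroxyls (the later O5 and O4 of the target); no stereocentre is touched.

Step 3
Reactants: 3 methyl 2,3-di-O-benzyl-4,6-O-[(R)-4-methoxybenzylidene]-α-D-glucopyranoside
Product: 4 methyl 2,3-di-O-benzyl-4-O-(4-methoxybenzyl)-α-D-glucopyranoside
Conditions: DIBAL-H (3 equiv), CH2Cl2–toluene, −40 → 0 °C; aq. Rochelle salt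
Reagents that add atoms: none
Why: Regioselective reductive acetal opening: aluminium binds the less hindered O6, the acetal C–O6 bond breaks and hydride reduces the oxocarbenium ion, which leaves PMB on O4 and frees the primary 6-OH.

Step 4
Reactants: 4 methyl 2,3-di-O-benzyl-4-O-(4-methoxybenzyl)-α-D-glucopyranoside
Product: 5 methyl 2,3-di-O-benzyl-6-deoxy-6-iodo-4-O-(4-methoxybenzyl)-α-D-glucopyranoside
Conditions: I2, PPh3, imidazole, toluene, 70 °C
Reagents that add atoms: iodine, II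
Why: Garegg–Samuelsson (Appel-type) iodination, an SN2 displacement of the alkoxyphosphonium ion at the only free, primary carbinol.

Step 5
Reactants: 5 methyl 2,3-di-O-benzyl-6-deoxy-6-iodo-4-O-(4-methoxybenzyl)-α-D-glucopyranoside
Product: 6 methyl 2,3-di-O-benzyl-6-deoxy-4-O-(4-methoxybenzyl)-α-D-xylo-hex-5-enopyranoside
Conditions: t-BuOK, THF, 0 °C → rt
Reagents that add atoms: none
Why: E2 dehydroiodination; H5 is the only β-hydrogen, so the exocyclic enol ether forms, the all-ether substrate tolerates the base, and the glucose C5 centre is deleted on purpose.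

Step 6
Reactants: 6 methyl 2,3-di-O-benzyl-6-deoxy-4-O-(4-methoxybenzyl)-α-D-xylo-hex-5-enopyranoside
Product: 7 (2S,3R,4S,5S)-3,4-bis(benzyloxy)-5-hydroxy-2-[(4-methoxybenzyl)oxy]cyclohexan-1-one
Conditions: Hg(OCOCF3)2 (10 mol %), acetone–H2O 2:1, rt
Reagents that add atoms: water, O
Why: Ferrier II carbocyclisation: Hg(II)-induced hydration of the enol ether and loss of methanol unmask a 5-keto-aldehyde whose mercury enolate (glucose C6) closes on the aldehyde (glucose C1) in a 6-(enolexo) aldol, forming the C1–C6 bond with C3–C5 untouched; the new carbinol (6-OH up, cis to 5-OBn, major) is removed in step 7.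

Step 7
Reactants: 7 (2S,3R,4S,5S)-3,4-bis(benzyloxy)-5-hydroxy-2-[(4-methoxybenzyl)oxy]cyclohexan-1-one
Product: 9 (4S,5R,6S)-4,5-bis(benzyloxy)-6-[(4-methoxybenzyl)oxy]cyclohex-2-en-1-one, via ketol mesylate 8 (not isolated)
Conditions: MsCl, Et3N, CH2Cl2, 0 °C → rt
Reagents that add atoms: methanesulfonyl chloride, CS(=O)(=O)Cl (its mesyl group is carried only by 8 and leaves again)
Why: Mesylation of the β-hydroxy ketone followed by E1cB elimination with Et3N gives the conjugated enone; the provisional C6 carbinol centre disappears and C3–C5 are untouched.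

Step 8
Reactants: 9 (4S,5R,6S)-4,5-bis(benzyloxy)-6-[(4-methoxybenzyl)oxy]cyclohex-2-en-1-one; 10 methylene dibenzoate
Product: 12 [(3S,4R,5S)-3,4-bis(benzyloxy)-5-[(4-methoxybenzyl)oxy]-6-oxocyclohex-1-en-1-yl]methyl benzoate, via hydroxymethyl enone 11 (not isolated)
Conditions: 10 (1.5 equiv), DMAP (25 mol %), PhCO2H (10 mol %), THF, 40 °C
Reagents that add atoms: none
Why: Proposed new method: a Lewis-base relay Morita–Baylis–Hillman benzoyloxymethylation in which the acylal 10 is both the anhydrous formaldehyde source and the benzoyl donor: DMAP attacks an ester carbonyl of 10 and the expelled BzOCH2O− fragments to monomeric CH2O and benzoate (so 10 ≡ CH2O + Bz2O, released only as fast as DMAP turns over); the same DMAP adds to C6 of enone 9 to give a β-pyridinium enolate that captures CH2O at C1 (new C1–C7 bond); aldolate 11 is benzoylated at once by N-benzoyl-DMAP+/Bz2O, which makes the reversible C–C bond formation irreversible, and benzoate/benzoic acid shuttle the α-proton for E1cB release of DMAP; no water or hydroxide is present, so the base-sensitive trialkoxy enone should not aromatise, 9 carries no other ester that could scramble, and no stereocentre is touched; the closest known reaction types are the DMAP-catalysed MBH hydroxymethylation of cyclic enones with aqueous formaldehyde and DMAP-catalysed acyl transfer from anhydrides, whereas an acylal as a combined C1/acyl donor in an MBH process has, to my knowledge, not been described.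

Step 9
Reactants: 12 [(3S,4R,5S)-3,4-bis(benzyloxy)-5-[(4-methoxybenzyl)oxy]-6-oxocyclohex-1-en-1-yl]methyl benzoate
Product: 13 [(3S,4R,5R,6S)-3,4-bis(benzyloxy)-6-hydroxy-5-[(4-methoxybenzyl)oxy]cyclohex-1-en-1-yl]methyl benzoate
Conditions: NaBH4, CeCl3·7H2O, MeOH–CH2Cl2, −78 °C
Reagents that add atoms: none
Why: Luche reduction: the hard Ce(III)/methoxyborohydride reagent adds 1,2 only, and axial attack from the upper face of the half-chair that holds the three ethers equatorial gives the equatorial 2-OH (down, trans to 3-OPMB), which sets C2; the benzoate is inert at −78 °C.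

Step 10
Reactants: 13 [(3S,4R,5R,6S)-3,4-bis(benzyloxy)-6-hydroxy-5-[(4-methoxybenzyl)oxy]cyclohex-1-en-1-yl]methyl benzoate
Product: 14 [(1R,2R,3R,4S,5R,6S)-4,5-bis(benzyloxy)-2-hydroxy-3-[(4-methoxybenzyl)oxy]-7-oxabicyclo[4.1.0]heptan-1-yl]methyl benzoate
Conditions: m-CPBA, Na2HPO4, CH2Cl2, 0 °C → rt
Reagents that add atoms: m-chloroperbenzoic acid, O=C(OO)c1cccc(Cl)c1
Why: Henbest hydroxyl-directed epoxidation: the pseudo-equatorial allylic 2-OH hydrogen-bonds the peracid and delivers oxygen to the lower face, which is also the face away from the allylic 5-OBn, so C1 and C6 are set with the oxirane cis to O2 and trans to O5.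

Step 11
Reactants: 14 [(1R,2R,3R,4S,5R,6S)-4,5-bis(benzyloxy)-2-hydroxy-3-[(4-methoxybenzyl)oxy]-7-oxabicyclo[4.1.0]heptan-1-yl]methyl benzoate
Product: 15 [(1R,2R,3R,4S,5R,6S)-4,5-bis(benzyloxy)-2,3-dihydroxy-7-oxabicyclo[4.1.0]heptan-1-yl]methyl benzoate
Conditions: DDQ, CH2Cl2–pH 7 buffer 10:1, 0 °C → rt
Reagents that add atoms: none
Why: Oxidative PMB cleavage (hydride abstraction from the electron-rich benzylic position, then hydrolysis of the oxocarbenium ion); plain benzyl ethers, the benzoate and the oxirane survive the buffered, near-neutral medium.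

Step 12
Reactants: 15 [(1R,2R,3R,4S,5R,6S)-4,5-bis(benzyloxy)-2,3-dihydroxy-7-oxabicyclo[4.1.0]heptan-1-yl]methyl benzoate
Product: 16 [(1S,2R,3S,4R,5R,6S)-2,3-diacetoxy-4,5-bis(benzyloxy)-7-oxabicyclo[4.1.0]heptan-1-yl]methyl benzoate
Conditions: Ac2O, pyridine, DMAP (cat.), CH2Cl2, 0 °C → rt
Reagents that add atoms: acetic anhydride, CC(=O)OC(C)=O
Why: DMAP-catalysed O-acetylation of both free secondary alcohols with retention at C2 and C3; no alkoxide is formed, so no Payne rearrangement of the epoxy alcohol occurs.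

Step 13
Reactants: 16 [(1S,2R,3S,4R,5R,6S)-2,3-diacetoxy-4,5-bis(benzyloxy)-7-oxabicyclo[4.1.0]heptan-1-yl]methyl benzoate
Product: 17 [(1S,2R,3S,4R,5R,6S)-2,3-diacetoxy-4,5-dihydroxy-7-oxabicyclo[4.1.0]heptan-1-yl]methyl benzoate (target)
Conditions: H2 (1 atm), 20 % Pd(OH)2/C, EtOAc, rt
Reagents that add atoms: none
Why: Heterogeneous hydrogenolysis of the two benzyl ethers under neutral conditions; the non-benzylic oxirane and the three esters are inert, and no base is present that could move an acetyl group to the freed 4-OH.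

## Compound list
1 | methyl α-D-glucopyranoside | CO[C@H]1O[C@H](CO)[C@@H](O)[C@H](O)[C@H]1O | starting material
2 | methyl 4,6-O-[(R)-4-methoxybenzylidene]-α-D-glucopyranoside | CO[C@H]1O[C@@H]2CO[C@@H](c3ccc(OC)cc3)O[C@H]2[C@H](O)[C@H]1O | intermediate
3 | methyl 2,3-di-O-benzyl-4,6-O-[(R)-4-methoxybenzylidene]-α-D-glucopyranoside | CO[C@H]1O[C@@H]2CO[C@@H](c3ccc(OC)cc3)O[C@H]2[C@H](OCc2ccccc2)[C@H]1OCc1ccccc1 | intermediate
4 | methyl 2,3-di-O-benzyl-4-O-(4-methoxybenzyl)-α-D-glucopyranoside | CO[C@H]1O[C@H](CO)[C@@H](OCc2ccc(OC)cc2)[C@H](OCc2ccccc2)[C@H]1OCc1ccccc1 | intermediate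
5 | methyl 2,3-di-O-benzyl-6-deoxy-6-iodo-4-O-(4-methoxybenzyl)-α-D-glucopyranoside | CO[C@H]1O[C@H](CI)[C@@H](OCc2ccc(OC)cc2)[C@H](OCc2ccccc2)[C@H]1OCc1ccccc1 | intermediate
6 | methyl 2,3-di-O-benzyl-6-deoxy-4-O-(4-methoxybenzyl)-α-D-xylo-hex-5-enopyranoside | CO[C@H]1OC(=C)[C@@H](OCc2ccc(OC)cc2)[C@H](OCc2ccccc2)[C@H]1OCc1ccccc1 | intermediate
7 | (2S,3R,4S,5S)-3,4-bis(benzyloxy)-5-hydroxy-2-[(4-methoxybenzyl)oxy]cyclohexan-1-one | COc1ccc(CO[C@H]2[C@H](OCc3ccccc3)[C@@H](OCc3ccccc3)[C@@H](O)CC2=O)cc1 | intermediate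
8 | 5-O-mesylate of 7 (ketol mesylate) | COc1ccc(CO[C@H]2[C@H](OCc3ccccc3)[C@@H](OCc3ccccc3)[C@@H](OS(C)(=O)=O)CC2=O)cc1 | intermediate (not isolated)
9 | (4S,5R,6S)-4,5-bis(benzyloxy)-6-[(4-methoxybenzyl)oxy]cyclohex-2-en-1-one | COc1ccc(CO[C@H]2[C@H](OCc3ccccc3)[C@@H](OCc3ccccc3)C=CC2=O)cc1 | intermediate
10 | methylene dibenzoate | O=C(OCOC(=O)c1ccccc1)c1ccccc1 | starting material
11 | (4S,5R,6S)-4,5-bis(benzyloxy)-2-(hydroxymethyl)-6-[(4-methoxybenzyl)oxy]cyclohex-2-en-1-one | COc1ccc(CO[C@H]2[C@H](OCc3ccccc3)[C@@H](OCc3ccccc3)C=C(CO)C2=O)cc1 | intermediate (not isolated)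
12 | [(3S,4R,5S)-3,4-bis(benzyloxy)-5-[(4-methoxybenzyl)oxy]-6-oxocyclohex-1-en-1-yl]methyl benzoate | COc1ccc(CO[C@H]2[C@H](OCc3ccccc3)[C@@H](OCc3ccccc3)C=C(COC(=O)c3ccccc3)C2=O)cc1 | intermediate
13 | [(3S,4R,5R,6S)-3,4-bis(benzyloxy)-6-hydroxy-5-[(4-methoxybenzyl)oxy]cyclohex-1-en-1-yl]methyl benzoate | COc1ccc(CO[C@H]2[C@H](OCc3ccccc3)[C@@H](OCc3ccccc3)C=C(COC(=O)c3ccccc3)[C@@H]2O)cc1 | intermediate
14 | [(1R,2R,3R,4S,5R,6S)-4,5-bis(benzyloxy)-2-hydroxy-3-[(4-methoxybenzyl)oxy]-7-oxabicyclo[4.1.0]heptan-1-yl]methyl benzoate | COc1ccc(CO[C@H]2[C@H](OCc3ccccc3)[C@@H](OCc3ccccc3)[C@@H]3O[C@]3(COC(=O)c3ccccc3)[C@@H]2O)cc1 | intermediate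
15 | [(1R,2R,3R,4S,5R,6S)-4,5-bis(benzyloxy)-2,3-dihydroxy-7-oxabicyclo[4.1.0]heptan-1-yl]methyl benzoate | O[C@H]1[C@H](OCc2ccccc2)[C@@H](OCc2ccccc2)[C@@H]2O[C@]2(COC(=O)c2ccccc2)[C@@H]1O | intermediate
16 | [(1S,2R,3S,4R,5R,6S)-2,3-diacetoxy-4,5-bis(benzyloxy)-7-oxabicyclo[4.1.0]heptan-1-yl]methyl benzoate | CC(=O)O[C@H]1[C@H](OCc2ccccc2)[C@@H](OCc2ccccc2)[C@@H]2O[C@]2(COC(=O)c2ccccc2)[C@@H]1OC(C)=O | intermediate
17 | [(1S,2R,3S,4R,5R,6S)-2,3-diacetoxy-4,5-dihydroxy-7-oxabicyclo[4.1.0]heptan-1-yl]methyl benzoate | CC(=O)O[C@H]1[C@H](O)[C@@H](O)[C@@H]2O[C@]2(COC(=O)c2ccccc2)[C@@H]1OC(C)=O | target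

Total step count: 13. Longest linear sequence: 13 (1 → 17; 10 is bought).

## Three steps most likely to fail

**Step 8 (the proposed new step).**
- Risk: DMAP may open the acylal too slowly, or the MBH cycle may stall in the aprotic medium.
- Fallback: known chemistry, cross-coupling in place of Lewis-base catalysis. It sets out from 9 and comes back to the route at 12.
- Johnson α-iodination of 9 (I2, pyridine, CH2Cl2, 0 °C → rt) gives (4S,5R,6S)-4,5-bis(benzyloxy)-2-iodo-6-[(4-methoxybenzyl)oxy]cyclohex-2-en-1-one F1.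
- Stille–Kosugi hydroxymethylation of F1 with Bu3SnCH2OH (Pd(PPh3)4, dioxane, 80 °C) gives the hydroxymethyl enone 11, now isolated.
- BzCl in pyridine (0 °C) converts 11 into 12.

**Step 10.**
- Risk: the alkene is deactivated by three allylic C–O bonds and the directing OH is pseudo-equatorial, so the peracid may react slowly or with eroded face selectivity.
- Fallback: a halohydrin route, in which the face is fixed by Markovnikov, trans-diaxial opening of an iodonium ion and no longer by hydrogen bonding. It sets out from 13 and comes back at 14.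
- NIS in DME–H2O (0 °C) gives [3,4-bis(benzyloxy)-1,6-dihydroxy-2-iodo-5-[(4-methoxybenzyl)oxy]cyclohexyl]methyl benzoate F2. In target numbering it has 1-OH and 2-OH down and 6-I up, because water attacks the tertiary C1 from below the upper-face iodonium ion.
- Ag2O in CH2Cl2 closes the 1-oxygen onto C6 with inversion to give 14.

**Step 3.**
- Risk: wrong regiochemistry of the acetal opening (6-O-PMB) or loss of the PMB group to the Lewis-acidic hydride.
- Fallback: no regioselective reduction; O4 and O6 are distinguished by primary-selective iodination. It sets out from 3 and comes back at 5.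
- Aqueous AcOH (80 %, 60 °C) removes the acetal and gives methyl 2,3-di-O-benzyl-α-D-glucopyranoside F3.
- I2/PPh3/imidazole (toluene, 70 °C) converts only the primary alcohol and gives methyl 2,3-di-O-benzyl-6-deoxy-6-iodo-α-D-glucopyranoside F4.
- 4-Methoxybenzyl trichloroacetimidate with catalytic La(OTf)3 (toluene, rt) etherifies O4 to give 5.

## Further compounds
F1 | step 8 | (4S,5R,6S)-4,5-bis(benzyloxy)-2-iodo-6-[(4-methoxybenzyl)oxy]cyclohex-2-en-1-one | COc1ccc(CO[C@H]2[C@H](OCc3ccccc3)[C@@H](OCc3ccccc3)C=C(I)C2=O)cc1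
F2 | step 10 | [3,4-bis(benzyloxy)-1,6-dihydroxy-2-iodo-5-[(4-methoxybenzyl)oxy]cyclohexyl]methyl benzoate (target numbering: 1-OH down, 2-OH down, 6-I up) | COc1ccc(CO[C@H]2[C@H](OCc3ccccc3)[C@@H](OCc3ccccc3)[C@@H](I)[C@@](O)(COC(=O)c3ccccc3)[C@@H]2O)cc1
F3 | step 3 | methyl 2,3-di-O-benzyl-α-D-glucopyranoside | CO[C@H]1O[C@H](CO)[C@@H](O)[C@H](OCc2ccccc2)[C@H]1OCc1ccccc1
F4 | step 3 | methyl 2,3-di-O-benzyl-6-deoxy-6-iodo-α-D-glucopyranoside | CO[C@H]1O[C@H](CI)[C@@H](O)[C@H](OCc2ccccc2)[C@H]1OCc1ccccc1
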